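**Plan** (chromene numbering of the target: O-1, C-2, C-3, C-4 ketone, C-4a, C-5 enol, C-6, C-7 ketone, C-8 quaternary, C-8a; ring A = carbocycle, ring B = dihydropyranone, ring C = temporary dihydropyran acetal)
- Retrosynthesis: CO2H ⇐ CHO ⇐ cyclic methyl acetal with O-5 (ring C); then the C-7–C-8 bond and the CH2–CH= bond of the C-8 prenyl group are cut together, giving dienone 21 and Me2C=CHMgBr; ring B is cut at O-1–C-8a; C-4a is cut from C-4 and from C-8a (two acylations of the thioester acetal 14).
- Forward order: ring C first (Michael addition/hemiacetalisation), then ring B (cyclodehydration), then ring A last through the C-7–C-8 bond.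
- Enabling feature: C-8 bears a CH2–CH=CMe2 arm and is γ to the C-4 ketone through the C-4a=C-8a enol-ether bond of ring B. A C-8=CH2 group is therefore a 1,6-acceptor whose CH2 becomes the prenyl CH2, and the resulting dienolate carbon lies 1,6 to the thioester carbon C-7, which ring C holds cis to C-4a.
- Stereochemistry: lavandulyl centre from (R)-lavandulol; C-2/C-3 (cis) from an Evans syn-aldol; benzylic centre from an iminium-catalysed Michael addition; C-8 in the key step from dienolate geometry plus shielding by the pseudoaxial phenyl of ring C.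

Key step: step 13

Assumption: (R)-lavandulol (1) is taken as a purchasable enantiopure terpene alcohol; the acetal carbon of ring C is carried as a mixture of anomers and written without configuration because it is lost in step 14, and 17 is drawn as its diketo tautomer.

Step 1
Reactants: 1 (R)-lavandulol
Product: 2 (R)-lavandulyl iodide
Conditions: I2, PPh3, imidazole, CH2Cl2, 0 °C → rt
Reagents that add atoms: iodine, II
Why: Appel-type iodination of the primary alcohol through its alkoxyphosphonium salt should leave the neighbouring stereocentre and both alkenes untouched.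

Step 2
Reactants: 2 (R)-lavandulyl iodide; 3 dimethyl malonate
Product: 4 dimethyl lavandulylmalonate
Conditions: NaH, THF/DMF, 0 → 60 °C
Reagents that add atoms: none
Why: Malonic ester alkylation, in which the soft and weakly basic sodiomalonate should displace the primary iodide by SN2 without E2 elimination; no new stereocentre is formed.

Step 3
Reactants: 4 dimethyl lavandulylmalonate
Product: 5 (4R)-7-methyl-4-(prop-1-en-2-yl)oct-6-enoic acid
Conditions: KOH, MeOH/H2O, 60 °C; aq HCl; then pyridine, 110 °C
Reagents that add atoms: potassium hydroxide, [K+].[OH-]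
Why: Saponification and thermal decarboxylation of the malonic acid (malonic ester synthesis) under non-acidic heating should give the chain-extended acid without touching the alkenes or the stereocentre.

Step 4
Reactants: 6 (4S)-4-benzyl-3-propanoyl-1,3-oxazolidin-2-one; 7 acetaldehyde
Product: 8 Evans syn-aldol adduct
Conditions: Bu2BOTf, iPr2NEt, CH2Cl2, −78 → 0 °C; MeCHO, −78 → 0 °C; pH 7 buffer, MeOH, 30% H2O2
Reagents that add atoms: none
Why: Evans syn-aldol reaction, in which the Z-boron enolate reacts through a closed chair transition state on the face opposite the benzyl group and so sets the (2S,3R) centres that become C-3 and C-2.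

Step 5
Reactants: 8 Evans syn-aldol adduct
Product: 9 (2S,3R)-3-hydroxy-N-methoxy-N,2-dimethylbutanamide
Conditions: MeNH(OMe)·HCl, AlMe3, CH2Cl2, −20 °C → rt; aq HCl work-up
Reagents that add atoms: N,O-dimethylhydroxylamine hydrochloride, CNOC.Cl
Why: Aluminium-amide aminolysis of the β-hydroxy imide (Weinreb amide formation) should release the auxiliary without epimerising the α-centre.

Step 6
Reactants: 9 (2S,3R)-3-hydroxy-N-methoxy-N,2-dimethylbutanamide
Product: 10 silyl ether of 9
Conditions: TBSOTf, 2,6-lutidine, CH2Cl2, −78 → 0 °C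
Reagents that add atoms: tert-butyldimethylsilyl trifluoromethanesulfonate, CC(C)(C)[Si](C)(C)OS(=O)(=O)C(F)(F)F
Why: Standard silylation of the secondary alcohol protects it during the two enolate acylations that follow.

Step 7
Reactants: 11 S-tert-butyl 3-oxobutanethioate; 12 (E)-cinnamaldehyde
Product: 13 lactol (ring C; 4S)
Conditions: (S)-2-[diphenyl(trimethylsilyloxy)methyl]pyrrolidine (10 mol %), PhCO2H (10 mol %), CH2Cl2, rt
Reagents that add atoms: none
Why: Iminium-catalysed Michael addition of the β-keto thioester followed by hemiacetalisation through the ketone enol; the diphenyl(silyloxy)methyl group of the (S)-amine shields one face of the E-iminium ion so that the benzylic centre should form as (S), and the ring fixes the enol geometry with the thioester cis to the methyl-bearing carbon.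

Step 8
Reactants: 13 lactol (ring C; 4S)
Product: 14 methyl acetal (ring C; 4S)
Conditions: MeOH, pyridinium p-toluenesulfonate (cat.), 3 Å molecular sieves, rt
Reagents that add atoms: methanol, CO
Why: Acid-catalysed acetalisation of the lactol (Fischer glycosidation type) masks the aldehyde carbon as a base-stable acetal; the anomeric mixture is of no consequence.

Step 9
Reactants: 14 methyl acetal (ring C; 4S); 10 silyl ether of 9
Product: 15 ketone (C-4 joined to the future C-4a)
Conditions: LiN(iPr)2 (2.2 equiv), 14 (2.2 equiv), THF, −78 °C; then 10 (1 equiv), −78 → −20 °C; aq NH4Cl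
Reagents that add atoms: none
Why: Vinylogous Claisen acylation, in which the γ-deprotonated β-alkoxy enoate attacks the Weinreb amide through its methyl-derived carbon (the α-carbon is fully substituted) and the chelated tetrahedral intermediate prevents over-addition, the α-centre of 10 being untouched.

Step 10
Reactants: 15 ketone (C-4 joined to the future C-4a); 5 (4R)-7-methyl-4-(prop-1-en-2-yl)oct-6-enoic acid
Product: 17 2-substituted 1,3-diketone (enol tautomers), via acid chloride 16 (not isolated)
Conditions: 5, 1-chloro-N,N,2-trimethylprop-1-en-1-amine, CH2Cl2, 0 °C → rt; the solution of 16 is added to 15, MgBr2·OEt2, iPr2NEt, CH2Cl2, 0 °C → rt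
Reagents that add atoms: none
Why: Soft-enolisation C-acylation of the doubly activated CH2 (magnesium enolate plus acid chloride) should give the 1,3-diketone, the acid chloride being made under neutral conditions so that no HCl adds to the alkenes.

Step 11
Reactants: 17 2-substituted 1,3-diketone (enol tautomers)
Product: 18 dihydropyranone (ring B closed)
Conditions: HF·pyridine, pyridine, THF, 0 °C → rt
Reagents that add atoms: none
Why: Desilylation frees the δ-hydroxyl, which should add to the lavandulyl-side ketone and dehydrate (cyclodehydration to a 2,3-dihydro-4H-pyran-4-one) with retention at both aldol-derived centres, giving the cis-2,3-dimethyl ring B; the ring C carbon is a vinylogous thiocarbonate and is not attacked.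

Step 12
Reactants: 18 dihydropyranone (ring B closed)
Product: 21 exocyclic methylene dienone, via Mannich base 19 (not isolated), via ammonium iodide 20 (not isolated)
Conditions: LiN(SiMe3)2 (1.05 equiv), THF, −78 °C; [Me2N=CH2]I, −78 → 0 °C; then MeI, CH2Cl2, rt; then aq NaHCO3, rt; 21 is used at once
Reagents that add atoms: N,N-dimethylmethyleneiminium iodide, C=[N+](C)C.[I-]
Why: Mannich reaction of the extended lithium dienolate, formed at the most acidic side-chain CH2 (vinylogous to both the C-4 ketone and the thioester), followed by N-methylation and E1cB (Hofmann-type) elimination should install the C-8=CH2 group.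

Step 13
Reactants: 21 exocyclic methylene dienone; 22 (2-methylprop-1-en-1-yl)magnesium bromide
Product: 24 tricyclic methyl acetal (ring A closed; 8S), via bromomagnesium dienolate 23 (not isolated)
Conditions: 22 (1.3 equiv, slow addition), CuBr·SMe2 (20 mol %), THF, −78 °C; then −78 → 0 °C; aq NH4Cl
Reagents that add atoms: none
Why: Copper-catalysed 1,6-addition of the alkenyl Grignard reagent to the exocyclic methylene of the cross-conjugated dienone (O=C-4–C-4a=C-8a–C=CH2) should give the bromomagnesium dienolate 23, whose γ-carbon (the future C-8) then attacks the S-tert-butyl thioester carbon (C-7) with loss of tert-butylthiolate, assisted by the thiophilic copper. The closest known reaction type is the Michael–Claisen (Michael–Dieckmann) ring closure of a conjugate-addition enolate onto an activated ester. Ring A closes in a 6-(enolendo)-exo-trig mode through the C-7–C-8 bond; attack through C-4a would need a four-membered ring, and O-acylation at O-4 should be reversible because thiolate reopens the enol lactone, whereas C-acylation is not. The configuration at C-8 rests on two elements: the dienone should react in the s-cis conformer in which the small methylene, not the CH2 of the lavandulyl arm, eclipses the fully substituted C-4a, so that in 23 the new prenyl CH2 is cis to C-4a and the lavandulyl CH2 is cis to O-1; and rings B and C are twisted about the C-4a–C-5 axis, so C-8 reaches C-7 from the face of ring C opposite the pseudoaxial phenyl group, which should place the lavandulyl arm syn to phenyl and give (8S). The step needs 1,6-addition rather than 1,2-addition at the thioester or the C-4 carbonyl, which the copper catalyst, the low temperature and the bulk of the S-tert-butyl group should secure.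

Step 14
Reactants: 24 tricyclic methyl acetal (ring A closed; 8S)
Product: 25 aldehyde (in equilibrium with its lactol)
Conditions: AcOH/THF/H2O (3:1:1), 40 °C
Reagents that add atoms: water, O
Why: Mild acid hydrolysis of the acetal should be easy because the ring oxygen leaves as a vinylogous acid (the C-5 enol of the β-triketone system), unmasking the aldehyde without protonating the prenyl or isopropenyl groups.

Step 15
Reactants: 25 aldehyde (in equilibrium with its lactol)
Product: 26 target acid
Conditions: NaClO2, NaH2PO4, 2-methylbut-2-ene (large excess), t-BuOH/H2O, 0 °C → rt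
Reagents that add atoms: sodium chlorite, [Na+].[O-]Cl=O
Why: Pinnick oxidation converts the aldehyde to the acid under buffered conditions in which the alkene scavenger removes hypochlorous acid, so the alkenes, the enol and the epimerisable C-3 centre should survive.

**Compound list**
1 | (R)-lavandulol, (2R)-5-methyl-2-(prop-1-en-2-yl)hex-4-en-1-ol | C=C(C)[C@@H](CC=C(C)C)CO | starting material
2 | (R)-lavandulyl iodide, (3R)-3-(iodomethyl)-2,6-dimethylhepta-1,5-diene | C=C(C)[C@@H](CC=C(C)C)CI | intermediate
3 | dimethyl malonate | COC(=O)CC(=O)OC | starting material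
4 | dimethyl 2-[(2S)-5-methyl-2-(prop-1-en-2-yl)hex-4-en-1-yl]propanedioate | C=C(C)[C@@H](CC=C(C)C)CC(C(=O)OC)C(=O)OC | intermediate
5 | (4R)-7-methyl-4-(prop-1-en-2-yl)oct-6-enoic acid | C=C(C)[C@@H](CC=C(C)C)CCC(=O)O | intermediate
6 | (4S)-4-benzyl-3-propanoyl-1,3-oxazolidin-2-one | CCC(=O)N1[C@@H](Cc2ccccc2)COC1=O | starting material
7 | acetaldehyde | CC=O | starting material
8 | (4S)-4-benzyl-3-[(2S,3R)-3-hydroxy-2-methylbutanoyl]-1,3-oxazolidin-2-one | O[C@H](C)[C@H](C)C(=O)N1[C@@H](Cc2ccccc2)COC1=O | intermediate
9 | (2S,3R)-3-hydroxy-N-methoxy-N,2-dimethylbutanamide | O[C@H](C)[C@H](C)C(=O)N(C)OC | intermediate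
10 | (2S,3R)-3-[(tert-butyldimethylsilyl)oxy]-N-methoxy-N,2-dimethylbutanamide | CC(C)(C)[Si](C)(C)O[C@H](C)[C@H](C)C(=O)N(C)OC | intermediate
11 | S-tert-butyl 3-oxobutanethioate | CC(=O)CC(=O)SC(C)(C)C | starting material
12 | (E)-cinnamaldehyde | O=C/C=C/c1ccccc1 | starting material
13 | S-tert-butyl (4S)-2-hydroxy-6-methyl-4-phenyl-3,4-dihydro-2H-pyran-5-carbothioate (anomers) | CC1=C(C(=O)SC(C)(C)C)[C@H](c2ccccc2)CC(O)O1 | intermediate
14 | S-tert-butyl (4S)-2-methoxy-6-methyl-4-phenyl-3,4-dihydro-2H-pyran-5-carbothioate (anomers) | CC1=C(C(=O)SC(C)(C)C)[C@H](c2ccccc2)CC(OC)O1 | intermediate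
15 | S-tert-butyl (4S)-6-[(3S,4R)-4-[(tert-butyldimethylsilyl)oxy]-3-methyl-2-oxopentyl]-2-methoxy-4-phenyl-3,4-dihydro-2H-pyran-5-carbothioate | CC(C)(C)[Si](C)(C)O[C@H](C)[C@H](C)C(=O)CC1=C(C(=O)SC(C)(C)C)[C@H](c2ccccc2)CC(OC)O1 | intermediate
16 | (4R)-7-methyl-4-(prop-1-en-2-yl)oct-6-enoyl chloride | C=C(C)[C@@H](CC=C(C)C)CCC(=O)Cl | intermediate
17 | S-tert-butyl (4S)-6-[(2R,3S,9R)-2-[(tert-butyldimethylsilyl)oxy]-3,12-dimethyl-4,6-dioxo-9-(prop-1-en-2-yl)tridec-11-en-5-yl]-2-methoxy-4-phenyl-3,4-dihydro-2H-pyran-5-carbothioate (diketo tautomer drawn) | CC(C)(C)[Si](C)(C)O[C@H](C)[C@H](C)C(=O)C(C(=O)CC[C@H](CC=C(C)C)C(C)=C)C1=C(C(=O)SC(C)(C)C)[C@H](c2ccccc2)CC(OC)O1 | intermediate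
18 | S-tert-butyl (4S)-6-{(2R,3S)-2,3-dimethyl-6-[(3R)-6-methyl-3-(prop-1-en-2-yl)hept-5-en-1-yl]-4-oxo-3,4-dihydro-2H-pyran-5-yl}-2-methoxy-4-phenyl-3,4-dihydro-2H-pyran-5-carbothioate | COC1C[C@@H](c2ccccc2)C(C(=O)SC(C)(C)C)=C(O1)C3=C(CC[C@H](CC=C(C)C)C(C)=C)O[C@H](C)[C@H](C)C3=O | intermediate
19 | Mannich base: 18 with a CH2NMe2 group on the side-chain carbon attached to C-6 of the pyranone (the future C-8; epimers) | COC1C[C@@H](c2ccccc2)C(C(=O)SC(C)(C)C)=C(O1)C3=C(C(CN(C)C)C[C@H](CC=C(C)C)C(C)=C)O[C@H](C)[C@H](C)C3=O | intermediate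
20 | N-methyl ammonium iodide of 19 | COC1C[C@@H](c2ccccc2)C(C(=O)SC(C)(C)C)=C(O1)C3=C(C(C[N+](C)(C)C)C[C@H](CC=C(C)C)C(C)=C)O[C@H](C)[C@H](C)C3=O.[I-] | intermediate
21 | S-tert-butyl (4S)-6-{(2R,3S)-2,3-dimethyl-6-[(4S)-7-methyl-4-(prop-1-en-2-yl)octa-1,6-dien-2-yl]-4-oxo-3,4-dihydro-2H-pyran-5-yl}-2-methoxy-4-phenyl-3,4-dihydro-2H-pyran-5-carbothioate | COC1C[C@@H](c2ccccc2)C(C(=O)SC(C)(C)C)=C(O1)C3=C(C(=C)C[C@H](CC=C(C)C)C(C)=C)O[C@H](C)[C@H](C)C3=O | intermediate
22 | (2-methylprop-1-en-1-yl)magnesium bromide | CC(C)=C[Mg]Br | starting material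
23 | bromomagnesium O-4 dienolate of the 1,6-adduct (exocyclic C-8=C-8a bond; prenyl CH2 cis to C-4a, lavandulyl CH2 cis to O-1) | COC1C[C@@H](c2ccccc2)C(C(=O)SC(C)(C)C)=C(O1)C3=C(O[Mg]Br)[C@@H](C)[C@@H](C)O/C3=C(/CC=C(C)C)C[C@H](CC=C(C)C)C(C)=C | intermediate
24 | tricyclic methyl acetal: (2R,3S,8S)-2,3-dimethyl-8-(3-methylbut-2-en-1-yl)-8-[(2S)-5-methyl-2-(prop-1-en-2-yl)hex-4-en-1-yl]-2,3-dihydro-4H-chromene-4,7(8H)-dione with O-5 and C-6 bridged by CH(OMe)–CH2–CH(Ph) (ring C; S at the benzylic carbon; anomers) | C=C(C)[C@@H](CC=C(C)C)C[C@]1(CC=C(C)C)C(=O)C3=C(OC(OC)C[C@H]3c4ccccc4)C2=C1O[C@H](C)[C@H](C)C2=O | intermediate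
25 | (3S)-3-[(2R,3S,8S)-5-hydroxy-2,3-dimethyl-8-(3-methylbut-2-en-1-yl)-8-[(2S)-5-methyl-2-(prop-1-en-2-yl)hex-4-en-1-yl]-4,7-dioxo-3,4,7,8-tetrahydro-2H-chromen-6-yl]-3-phenylpropanal | C=C(C)[C@@H](CC=C(C)C)C[C@]1(CC=C(C)C)C(=O)C([C@@H](CC=O)c2ccccc2)=C(O)C2=C1O[C@H](C)[C@H](C)C2=O | intermediate
26 | (3S)-3-[(2R,3S,8S)-5-hydroxy-2,3-dimethyl-8-(3-methylbut-2-en-1-yl)-8-[(2S)-5-methyl-2-(prop-1-en-2-yl)hex-4-en-1-yl]-4,7-dioxo-3,4,7,8-tetrahydro-2H-chromen-6-yl]-3-phenylpropanoic acid | C=C(C)[C@@H](CC=C(C)C)C[C@]1(CC=C(C)C)C(=O)C([C@@H](CC(=O)O)c2ccccc2)=C(O)C2=C1O[C@H](C)[C@H](C)C2=O | target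

**Step count:** 15 steps in total. Longest linear sequence: 10 steps (4, 5, 6, 9, 10, 11, 12, 13, 14, 15).

**Steps most likely to fail**

1. Step 13. What may go wrong: loss of control over the C-8 configuration (reaction through the other dienone conformer, or attack syn to phenyl), or 1,2-addition of the Grignard reagent to the thioester. Fallback, setting out from 18 and coming back at 24: 18 is deprotonated at the side-chain CH2 next to C-8a with LiN(SiMe3)2 (2.2 equiv) in THF in the presence of CuBr·SMe2 and warmed. The same thioester Claisen closure forms the C-7–C-8 bond, and the product should tautomerise to the aromatic 7-hydroxychromanone F1. C-Prenylation of the sodium phenoxide of F1 with dearomatisation (NaH, prenyl bromide, toluene, 0 °C), a known reaction of acylphloroglucinol-type phenols, then creates the quaternary centre in an alkylation step, again anti to the pseudoaxial phenyl group, and gives 24.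

2. Step 12. What may go wrong: deprotonation at C-3 of ring B in competition with the side-chain CH2 (epimerisation of the cis-dimethyl unit), or decomposition of the cross-conjugated triene during the elimination. Fallback, setting out from 5 and coming back at 21: the one-carbon unit is brought in before ring B exists. The dianion of 5 (LiN(iPr)2, 2.2 equiv, THF) is alkylated with chloromethyl methyl ether to give the α-(methoxymethyl) acid F2. F2 replaces 5 under the conditions of step 10 to give the diketone F3, and the conditions of step 11 give the pyranone F4, which carries CH2OMe on the future C-8. DBU in CH2Cl2 (E1cB loss of methanol from the doubly activated position) then gives 21 without a strong base acting on ring B.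

3. Step 9. What may go wrong: quenching of the dienolate by the more acidic product ketone and slow attack on the hindered α-branched amide, leading to incomplete conversion. Fallback, setting out from 10 and coming back at 15: 10 is reduced with iBu2AlH (THF, −78 °C) to the aldehyde F5. Vinylogous aldol addition of the lithium dienolate of 14 to F5 gives the β-hydroxy thioester F6 (carbinol epimers), and Dess–Martin oxidation gives 15.

**Further compounds**
F1 | step 13 | aromatic phenol: (2R,3S)-7-hydroxy-2,3-dimethyl-8-[(2S)-5-methyl-2-(prop-1-en-2-yl)hex-4-en-1-yl]chroman-4-one with O-5 and C-6 bridged by CH(OMe)–CH2–CH(Ph) (ring C; S at the benzylic carbon; anomers) | C=C(C)[C@@H](CC=C(C)C)Cc1c(O)c3c(OC(OC)C[C@H]3c4ccccc4)c2c1O[C@H](C)[C@H](C)C2=O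
F2 | step 12 | (4S)-2-(methoxymethyl)-7-methyl-4-(prop-1-en-2-yl)oct-6-enoic acid (C-2 epimers) | C=C(C)[C@@H](CC=C(C)C)CC(COC)C(=O)O
F3 | step 12 | diketone: 17 with a CH2OMe group on the carbon α to the lavandulyl-side ketone (epimers; diketo tautomer drawn) | CC(C)(C)[Si](C)(C)O[C@H](C)[C@H](C)C(=O)C(C(=O)C(COC)C[C@H](CC=C(C)C)C(C)=C)C1=C(C(=O)SC(C)(C)C)[C@H](c2ccccc2)CC(OC)O1
F4 | step 12 | pyranone: 18 with a CH2OMe group on the side-chain carbon attached to C-6 of the pyranone (epimers) | COC1C[C@@H](c2ccccc2)C(C(=O)SC(C)(C)C)=C(O1)C3=C(C(COC)C[C@H](CC=C(C)C)C(C)=C)O[C@H](C)[C@H](C)C3=O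
F5 | step 9 | (2S,3R)-3-[(tert-butyldimethylsilyl)oxy]-2-methylbutanal | CC(C)(C)[Si](C)(C)O[C@H](C)[C@H](C)C=O
F6 | step 9 | β-hydroxy thioester: 15 with CH(OH) in place of the side-chain ketone (carbinol epimers) | CC(C)(C)[Si](C)(C)O[C@H](C)[C@H](C)C(O)CC1=C(C(=O)SC(C)(C)C)[C@H](c2ccccc2)CC(OC)O1
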